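**Strategy**

The furanone ring is opened at O1–C5 to a cis-enynoic acid, whose anti 5-exo-dig iodolactonisation closes the ring and sets the (E)-iodomethylene group. What remains, the C3=C4 alkene with Br on C4 and the carbinol C1' and the carboxyl C2 on C3, is a β-halo Morita–Baylis–Hillman ester. Everything rests on forming the C3–C1' bond by a catalytic enantioselective three-component coupling of methyl 3-bromopropiolate, iodotrimethylsilane and butanal. In one operation it gives this bond, the C1' stereocentre, the tetrasubstituted alkene and a C4–I handle cis to the ester, which a Sonogashira coupling then turns into the C5 alkyne.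

Key step: step 2

Remark on numbering: ring atoms are O1, C2 (C=O), C3, C4 (Br), C5; C1' is the carbinol carbon, which is (R) in the target.
Remark on the catalyst: the (S)-oxazaborolidinium ion is assigned to the (R)-carbinol from its usual aldehyde-binding model; the configuration of 6 should be checked by Mosher ester analysis, and the (R)-catalyst used if the sense proves opposite.

**Route**

Step 1
Reactants: 1 methyl propiolate
Product: 2 methyl 3-bromopropiolate
Conditions: NBS, AgNO3 (10 mol %), acetone, rt
Reagents that add atoms: N-bromosuccinimide, O=C1CCC(=O)N1Br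
Why: Silver-catalysed electrophilic bromination of a terminal alkyne (silver acetylide, then Br+ transfer from NBS) is the standard route to 1-bromoalkynes and tolerates the ester.

Step 2
Reactants: 2 methyl 3-bromopropiolate; 3 butanal
Product: 6 methyl (2Z)-3-bromo-2-[(1R)-1-hydroxybutyl]-3-iodoprop-2-enoate, via silyl allenoate 4 (not isolated), via silyl ether 5 (not isolated)
Conditions: TMSI, (S)-o-tolyl oxazaborolidinium triflimide (20 mol %), CH2Cl2, −78 °C; then 1 M HCl, THF, 0 °C
Reagents that add atoms: iodotrimethylsilane, C[Si](C)(C)I
Why: Proposed new method: silyl iodide should add in conjugate fashion to the O-silylated bromo-ynoate to give the gem-bromo-iodo silyl allenoate 4, whose central carbon attacks butanal bound to the chiral oxazaborolidinium ion in a Mukaiyama-type aldol, so that the C3–C1' bond, the C–I bond and the tetrasubstituted alkene arise together. The closest known reaction type is the oxazaborolidinium-catalysed three-component coupling of TMSI, alkyl propiolates and aldehydes to (Z)-β-iodo Morita–Baylis–Hillman esters (halo-aldol reaction); the new element is a halogen already on the alkyne terminus. No ring is closed. The C1' stereocentre is set by the catalyst: the aldehyde is held by B–O coordination and a formyl C–H···O contact so that the allenoate should add to its Si face, giving (R). The step needs the carbinol cis to Br and iodine cis to the ester; the aldehyde approaches in the plane of the two halogens and should enter anti to the larger iodine (longer C–I bond, larger radius), as it enters anti to iodine in the propiolate series, but the preference over bromine is expected to be only moderate. The minor alkene isomer cannot lactonise in step 5 and is removed there as an acid.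

Step 3
Reactants: 6 methyl (2Z)-3-bromo-2-[(1R)-1-hydroxybutyl]-3-iodoprop-2-enoate; 7 ethynyltrimethylsilane
Product: 8 methyl (2E)-3-bromo-2-[(1R)-1-hydroxybutyl]-5-(trimethylsilyl)pent-2-en-4-ynoate
Conditions: PdCl2(PPh3)2 (3 mol %), CuI (5 mol %), Et3N, THF, 0 °C to rt
Reagents that add atoms: none
Why: Chemoselective Sonogashira coupling, in which Pd(0) inserts into the C–I bond much faster than into the geminal C–Br bond and with retention of alkene geometry, so the alkyne should end cis to the ester and Br stay cis to the carbinol.

Step 4
Reactants: 8 methyl (2E)-3-bromo-2-[(1R)-1-hydroxybutyl]-5-(trimethylsilyl)pent-2-en-4-ynoate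
Product: 9 (2E)-3-bromo-2-[(1R)-1-hydroxybutyl]pent-2-en-4-ynoic acid
Conditions: LiOH·H2O, THF/H2O (3:1), 0 °C to rt; then 1 M HCl to pH 3
Reagents that add atoms: lithium hydroxide (aqueous), [Li+].[OH-]
Why: Saponification of the methyl ester together with hydroxide-induced protodesilylation of the alkynylsilane should free the acid and the terminal alkyne in one operation without touching C1' or the alkene geometry.

Step 5
Reactants: 9 (2E)-3-bromo-2-[(1R)-1-hydroxybutyl]pent-2-en-4-ynoic acid
Product: 10 (5E)-4-bromo-3-[(1R)-1-hydroxybutyl]-5-(iodomethylidene)furan-2(5H)-one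
Conditions: I2, NaHCO3, MeCN, 0 °C to rt, dark
Reagents that add atoms: iodine, II
Why: Iodolactonisation, in which I+ activates the terminal alkyne and the cis carboxylate closes 5-exo-dig at the internal carbon by anti addition, should place iodine trans to the ring oxygen, which is the (E)-iodomethylene geometry of the target.

**Compound list**

1 | methyl propiolate (methyl prop-2-ynoate) | C#CC(=O)OC | starting material
2 | methyl 3-bromopropiolate | BrC#CC(=O)OC | intermediate
3 | butanal | CCCC=O | starting material
4 | 3-bromo-3-iodo-1-methoxy-1-(trimethylsilyloxy)propa-1,2-diene (silyl allenoate) | COC(O[Si](C)(C)C)=C=C(Br)I | intermediate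
5 | methyl (2Z)-3-bromo-3-iodo-2-[(1R)-1-(trimethylsilyloxy)butyl]prop-2-enoate | CCC[C@@H](O[Si](C)(C)C)/C(C(=O)OC)=C(\Br)I | intermediate
6 | methyl (2Z)-3-bromo-2-[(1R)-1-hydroxybutyl]-3-iodoprop-2-enoate (I cis to ester, Br cis to carbinol) | CCC[C@@H](O)/C(C(=O)OC)=C(\Br)I | intermediate
7 | ethynyltrimethylsilane | C#C[Si](C)(C)C | starting material
8 | methyl (2E)-3-bromo-2-[(1R)-1-hydroxybutyl]-5-(trimethylsilyl)pent-2-en-4-ynoate (alkyne cis to ester) | CCC[C@@H](O)/C(C(=O)OC)=C(\Br)C#C[Si](C)(C)C | intermediate
9 | (2E)-3-bromo-2-[(1R)-1-hydroxybutyl]pent-2-en-4-ynoic acid | CCC[C@@H](O)/C(C(=O)O)=C(\Br)C#C | intermediate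
10 | (5E)-4-bromo-3-[(1R)-1-hydroxybutyl]-5-(iodomethylidene)furan-2(5H)-one | CCC[C@@H](O)C1=C(Br)/C(=C\I)OC1=O | target

**Step count and risks**

Total steps: 5. Longest linear sequence: 5 steps (1 → 2 → 6 → 8 → 9 → 10).

Most likely to fail, in this order:

First, step 2 (Proposed new method). The aldehyde may discriminate poorly between iodine and bromine when it approaches the allenoate, giving a mixture of alkene isomers. The halogens may scramble through reversible loss of halide from 4. Enantiofacial control may erode on a gem-dihalo allenoate. The fallback uses known chemistry, sets out from butanal 3 and commercial 1,4-bis(trimethylsilyl)buta-1,3-diyne, and comes back at 8. Mono-desilylation with MeLi·LiBr gives lithium 4-(trimethylsilyl)buta-1,3-diyn-1-ide F1, which methyl chloroformate acylates to methyl 5-(trimethylsilyl)penta-2,4-diynoate F2. Ti(O-i-Pr)4/2 i-PrMgCl at −78 °C converts the ynoate triple bond into the titanacyclopropene complex F3. Butanal inserts at the ester α-carbon to give the oxatitanacyclopentene F4, in which titanium on C4 is cis to the carbinol by ring constraint. NBS cleaves the C–Ti bond with retention to give racemic methyl (2E)-3-bromo-2-(1-hydroxybutyl)-5-(trimethylsilyl)pent-2-en-4-ynoate F5. Dess–Martin oxidation gives methyl (2E)-3-bromo-2-butanoyl-5-(trimethylsilyl)pent-2-en-4-ynoate F6, and CBS reduction ((S)-Me-oxazaborolidine, catecholborane, −78 °C; the alkenyl group acts as the large substituent) should set (R) and give 8.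

Second, step 4. Hydroxide may substitute the vinylic bromide or add in conjugate (1,6) fashion to the desilylated enynoate before the hindered ester is cleaved. The fallback sets out from 8 and comes back at 10, bypassing the free acid. Buffered fluoride (TBAF/AcOH, THF, 0 °C) removes only the silyl group to give methyl (2E)-3-bromo-2-[(1R)-1-hydroxybutyl]pent-2-en-4-ynoate F7. Iodine (or ICl) in CH2Cl2 then cyclises the ester carbonyl oxygen 5-exo onto the iodonium-activated alkyne, and iodide demethylates the resulting oxocarbenium ion.

Third, step 5. Closure may occur in the 6-endo mode to an iodopyranone, or the light-sensitive dienyl iodide may degrade under excess iodine. The fallback sets out from 9 and comes back at 10. Stoichiometric Hg(OCOCF3)2 followed by NaCl should effect anti 5-exo oxymercuration to (5E)-4-bromo-5-[(chloromercurio)methylidene]-3-[(1R)-1-hydroxybutyl]furan-2(5H)-one F8. Iododemercuration with I2 proceeds with retention and should give 10.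

Further compounds
F1 | step 2 | lithium 4-(trimethylsilyl)buta-1,3-diyn-1-ide | [Li]C#CC#C[Si](C)(C)C
F2 | step 2 | methyl 5-(trimethylsilyl)penta-2,4-diynoate | COC(=O)C#CC#C[Si](C)(C)C
F3 | step 2 | titanacyclopropene complex of F2 with Ti(O-i-Pr)2 | COC(=O)C1=C(C#C[Si](C)(C)C)[Ti]1(OC(C)C)OC(C)C
F4 | step 2 | oxatitanacyclopentene from F3 and butanal | CCCC1O[Ti](OC(C)C)(OC(C)C)C(C#C[Si](C)(C)C)=C1C(=O)OC
F5 | step 2 | racemic methyl (2E)-3-bromo-2-(1-hydroxybutyl)-5-(trimethylsilyl)pent-2-en-4-ynoate | CCCC(O)/C(C(=O)OC)=C(\Br)C#C[Si](C)(C)C
F6 | step 2 | methyl (2E)-3-bromo-2-butanoyl-5-(trimethylsilyl)pent-2-en-4-ynoate | CCCC(=O)/C(C(=O)OC)=C(\Br)C#C[Si](C)(C)C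
F7 | step 4 | methyl (2E)-3-bromo-2-[(1R)-1-hydroxybutyl]pent-2-en-4-ynoate | CCC[C@@H](O)/C(C(=O)OC)=C(\Br)C#C
F8 | step 5 | (5E)-4-bromo-5-[(chloromercurio)methylidene]-3-[(1R)-1-hydroxybutyl]furan-2(5H)-one | CCC[C@@H](O)C1=C(Br)/C(=C\[Hg]Cl)OC1=O
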